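## The problem

Numbering used throughout: cyclohexane C1 (C–OH), C2, C3 (CHBr), C4 (CMeCl), C5, C6; cyclopentane C1' (quaternary, methyl-bearing), C2' (CMe2), C3' (CHBr).

- The target 22 joins the two rings through one bond between two fully substituted carbons, the tertiary carbinol C1 and the quaternary C1', which is itself flanked by the gem-dimethyl carbon C2'.
- Five stereocentres have to be set: C1' and C3' (bromine cis to the cyclohexyl group), and C1, C3 and C4 (hydroxyl and chlorine cis, bromine trans to both).
- The two sets are separated by the freely rotating C1–C1' bond, so the cyclopentane cannot be relied on to control the cyclohexane. Within the cyclopentane C1' biases C3' only weakly, so C3' is better set by a reagent.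
- With the bulky cyclopentyl group equatorial, the C3 bromine and C4 chlorine are both equatorial and the C4 methyl is axial. Anti addition of BrCl to a 4-methylcyclohex-3-enol under chair control gives the diaxial pattern instead, so the halogens need another device.
- The functional groups are fragile: a tertiary chloride beside a secondary bromide, a second, neopentylic secondary bromide, and a tertiary alcohol. A cation at C1 would sit next to the strained quaternary C1' and invite 1,2-shift with ring expansion, so conditions that ionise C1, strong base and reducing metals must be avoided late.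
- The enabling feature is that C1 and C4 are 1,4-related, fully substituted carbons that carry their heteroatoms on the same face, linked by C2–C3 and by C5–C6. This is the pattern of a 7-oxabicyclo[2.2.1]heptane, that is of a 2,5-disubstituted furan (C1 to C4 and the oxygen) that has taken up a two-carbon dienophile (C5, C6).

## Retrosynthesis

**22 ⇒ 20 ⇒ 19 (carboxyl on C6).** No ring bond is cut; a carboxyl group is put back on C6 (acid 20, its 2,2,2-trifluoroethyl ester 19). This is the ester of the dienophile. It is removed last for two reasons. On C6 it is the β-substituent of C1 and tempers heterolysis of the C1–O bond when the bridge is opened. The C6 radical of the decarboxylation also has no β-halogen, whereas a radical at C5 would sit next to C4–Cl. 20 is no simpler than 22; the forward steps need only be mild (saponification at 0 °C, radical decarboxylation that spares C–Br and C–Cl).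

**19 ⇒ 18 (C4–Cl cut, C4–O re-formed).** The cis hydroxyl/chlorine pair is traced to the oxygen bridge of the endo-bromo ether 18. Direct bromochlorination of a cyclohexene is the neighbouring option, but chair control places bromine cis to the hydroxyl. In 18 the bridge holds the ring as a boat and the C3 bromine anti-periplanar to the C4–O bond. The forward step must break C4–O, not C1–O, and return chloride to the face the oxygen leaves (retention through a bromonium ion). 18 has one stereocentre less to worry about than 19, because C4 is tied to C1.

**18 ⇒ 16 ⇒ 14 (C3–Br cut back to the alkene).** The endo bromide comes from the exo alcohol 16 by inversion, and 16 from the alkene of 14 by hydroboration. Electrophilic bromine on the alkene would enter exo and is no alternative. The forward steps need boron at C3 (the alkene carbon away from the crowded cyclopentyl bridgehead) and a clean backside displacement.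

**14 ⇒ 12 + 13 (C1–C6 and C4–C5 cut).** This is the retro-Diels–Alder step. It removes the carbocycle and three stereocentres at once and leaves the furan 12 and 2,2,2-trifluoroethyl acrylate 13.
- The cut is preferred over opening the ring elsewhere because it is the only one that delivers C1 and C4 with their heteroatom relationship already fixed.
- The ester is placed on C6. In a Lewis-acid-catalysed, asynchronous cycloaddition the unsubstituted acrylate carbon makes the short bond and should seek the less hindered, methyl-bearing furan carbon, so the ester carbon closes onto C1.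
- The forward reaction must attack one face of the furan; the adjacent quaternary centre gives little bias, so a chiral Lewis acid on the acrylate has to impose it.

**12 ⇒ 11 ⇒ 10 (C3'–Br cut back to the ketone).** The bromide comes from alcohol 11 with inversion, and 11 from ketone 10. Reagent control in the reduction is chosen over substrate control because the two faces of 10 differ only by methyl against furyl at the remote C1'.

**10 ⇒ 9 ⇒ 7 ⇒ 6 (two C2'–CH3 bonds cut).** The gem-dimethyl group is introduced by enolate alkylation of ketone 6. The carbon between the carbonyl and the quaternary centre is the hindered α-position, so the other α-position is blocked first (7), methylated twice (9) and unblocked. 6 is much simpler than 10, and the price is two blocking-group steps.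

**6 ⇒ 1 + 2 (C1'–furyl bond cut).** The quaternary stereocentre is made by enantioselective conjugate addition of a 5-methyl-2-furyl metal reagent (from 2-methylfuran 1) to 3-methylcyclopent-2-en-1-one 2. Both are commercial, and this one catalytic step supplies the absolute configuration on which all later centres depend.

## Roads not taken

**Alternative 1:** The cut is the C1'–CH3 bond, traced back to a cyclopropane methylene. In the forward key step Et2Zn and CH2I2 cyclopropanate a cyclopentene under the direction of the free C3' hydroxyl and give the bicyclo[3.1.0]hexanol A1; reductive opening of the exocyclic cyclopropane bond would later unveil the angular methyl.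
- Merit: hydroxyl-directed cyclopropanation is among the most reliable stereospecific reactions, and it ties the C1' configuration to the C3' oxygen with certainty. In this respect it is better than the chosen plan, which needs two independent catalyst-controlled steps (steps 1 and 5) for the same pair of centres.
- Weak points: the cyclopropane must be cleaved at one of its three bonds only. More seriously, the six-membered ring of A1 is a symmetrical ketal in which C1 is not yet a stereocentre, so C1, C3 and C4 would have to be created relative to the remote cyclopentane by a desymmetrising step with no relay. The bromine/chlorine pair would still face the chair-control problem.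
- Comparison: the chosen plan sets C1 and C4 in one cycloaddition and keeps them tied by the bridge, which A1 cannot offer.

**Alternative 2:** The cut is the C1'–C5' bond. In the forward key step BF3·OEt2 opens a spiro-epoxide and a cyclobutanol methylene migrates with inversion, giving the hydroxy ketone A2.
- Merit: one stereospecific, strain-driven step forms the congested C1–C1' junction with the C1 oxygen in place. This is more direct than the chosen plan, which reaches that junction only through a furan and a cycloaddition.
- Weak points: the ketone of A2 sits on C2', which must become the gem-dimethyl carbon (carbonyl to CMe2 next to a quaternary centre), and C3' still needs its bromine, so several hard steps follow. As in A1 the cyclohexane is a symmetrical ketal, and the configuration of C1, C3 and C4 relative to C1' is left open.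
- Comparison: against the elegance of the ring expansion the chosen plan sets an early, simple cyclopentane synthesis and full control of the cyclohexane centres.

**Alternative 3:** The cut is the C1'–C2' bond. In the forward key step a bromine-bridged cation closes the cyclopentane onto a tetrasubstituted alkene and water is captured at C1, giving the cyclohexenol A3.
- Merit: it is by far the shortest road. One step creates the bromide, the gem-dimethyl carbon, the quaternary centre and the carbinol, and it mirrors the likely biogenesis. In step count the chosen plan cannot compete.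
- Weak points: bromonium-initiated cyclisations of this kind are hard to steer (five- against six-membered closure, facial selectivity of water capture, absolute configuration). A3 would still need BrCl added with bromine trans and chlorine cis to the hydroxyl, which is the pattern chair-controlled addition disfavours.
- Comparison: the chosen plan answers with catalyst control of each stereocentre and with the oxygen bridge for the halogen pattern.

Key step: step 7

Remarks on assumptions:
- Regiochemistry: the cycloaddition is assumed to place the ester carbon on the side of the cyclopentyl-bearing bridgehead (short bond at the methyl-bearing furan carbon), as argued under step 7.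
- Catalyst sense: the ligand and catalyst enantiomers named in steps 1 and 7 are those expected to give 6 and 14; if either favours the antipodal sense, its mirror-image form is used without other change.

## Route

Step 1
Reactants: 1 2-methylfuran; 2 3-methylcyclopent-2-en-1-one
Product: 6 (3R)-3-methyl-3-(5-methylfuran-2-yl)cyclopentan-1-one, via (5-methylfuran-2-yl)lithium 3 (not isolated), via dimethyl(5-methylfuran-2-yl)aluminium 4 (not isolated), via dimethylaluminium enolate 5 (not isolated)
Conditions: n-BuLi, THF, 0 °C; Me2AlCl, −78 °C → rt; then 2, Cu(OTf)2 (5 mol %), [Ag(NHC)]2 (2.5 mol %, NHC = (4S,5S)-3-(2,6-diethylphenyl)-4,5-diphenyl-1-(2-sulfonatophenyl)imidazolidin-2-ylidene), THF, −30 °C; aq. NH4Cl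
Reagents that add atoms: none
Why: Copper-catalysed enantioselective conjugate addition of an aryl(dimethyl)aluminium reagent to a β-methyl cyclic enone; the furyl group is transferred in preference to methyl and the chiral carbene ligand selects the enone face, which sets the quaternary centre (R).

Step 2
Reactants: 6 (3R)-3-methyl-3-(5-methylfuran-2-yl)cyclopentan-1-one
Product: 7 (2E,4R)-2-[(dimethylamino)methylidene]-4-methyl-4-(5-methylfuran-2-yl)cyclopentan-1-one
Conditions: t-BuOCH(NMe2)2, toluene, 100 °C
Reagents that add atoms: tert-butoxybis(dimethylamino)methane, CN(C)C(OC(C)(C)C)N(C)C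
Why: The aminal ester condenses at the only unhindered α-methylene (the one remote from the quaternary carbon) and gives the vinylogous amide, a known blocking group for that side of a ketone; no stereocentre is formed and the quaternary centre is untouched.

Step 3
Reactants: 7 (2E,4R)-2-[(dimethylamino)methylidene]-4-methyl-4-(5-methylfuran-2-yl)cyclopentan-1-one
Product: 9 (3R,5E)-5-[(dimethylamino)methylidene]-2,2,3-trimethyl-3-(5-methylfuran-2-yl)cyclopentan-1-one, via monomethyl enaminone 8 (not isolated)
Conditions: KOt-Bu (3.5 equiv), MeI (6 equiv), THF/t-BuOH, 0 °C → rt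
Reagents that add atoms: iodomethane, CI
Why: With the other side blocked only the carbon between carbonyl and quaternary centre can be enolised, so it is methylated twice through 8 (α'-alkylation of a blocked ketone); the transient methine centre ends as the gem-dimethyl carbon.

Step 4
Reactants: 9 (3R,5E)-5-[(dimethylamino)methylidene]-2,2,3-trimethyl-3-(5-methylfuran-2-yl)cyclopentan-1-one
Product: 10 (3R)-2,2,3-trimethyl-3-(5-methylfuran-2-yl)cyclopentan-1-one
Conditions: KOH, H2O/ethylene glycol, 110 °C
Reagents that add atoms: none
Why: Hydroxide adds to the vinylogous amide and expels dimethylamine, and the resulting α-formyl ketone loses formate by retro-Claisen cleavage; the 2,5-dialkylfuran is stable to base and no stereocentre can epimerise.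

Step 5
Reactants: 10 (3R)-2,2,3-trimethyl-3-(5-methylfuran-2-yl)cyclopentan-1-one
Product: 11 (1R,3R)-2,2,3-trimethyl-3-(5-methylfuran-2-yl)cyclopentan-1-ol
Conditions: (S)-1-methyl-3,3-diphenyltetrahydro-1H,3H-pyrrolo[1,2-c][1,3,2]oxazaborole (20 mol %), BH3·SMe2, THF, −20 °C; MeOH
Reagents that add atoms: none
Why: Corey–Bakshi–Shibata reduction; the catalyst distinguishes the quaternary flank of the ketone from the methylene flank, and the S catalyst should deliver hydride to the face that gives the 1R carbinol (hydroxyl trans to the furyl group), largely independent of the remote quaternary centre.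

Step 6
Reactants: 11 (1R,3R)-2,2,3-trimethyl-3-(5-methylfuran-2-yl)cyclopentan-1-ol
Product: 12 2-[(1R,3S)-3-bromo-1,2,2-trimethylcyclopentyl]-5-methylfuran
Conditions: PPh3, CBr4, CH2Cl2, 0 °C → reflux
Reagents that add atoms: tetrabromomethane, BrC(Br)(Br)Br
Why: Appel reaction; bromide displaces the alkoxyphosphonium group with inversion (SN2), which places bromine cis to the furyl group (3S), and the neutral conditions avoid a cation that would rearrange beside the gem-dimethyl carbon.

Step 7
Reactants: 12 2-[(1R,3S)-3-bromo-1,2,2-trimethylcyclopentyl]-5-methylfuran; 13 2,2,2-trifluoroethyl acrylate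
Product: 14 2,2,2-trifluoroethyl (1S,2S,4S)-1-[(1R,3S)-3-bromo-1,2,2-trimethylcyclopentyl]-4-methyl-7-oxabicyclo[2.2.1]hept-5-ene-2-carboxylate (ester endo)
Conditions: 13 (3 equiv), (R)-1-(2-methylphenyl)-3,3-diphenyltetrahydro-1H,3H-pyrrolo[1,2-c][1,3,2]oxazaborole (20 mol %), AlBr3 (16 mol %), CH2Cl2, −78 °C; Et3N
Reagents that add atoms: none
Why: The AlBr3-activated oxazaborolidine binds the ester carbonyl of 13, and the electron-rich 2,5-dialkylfuran 12 adds across its 2,5-positions in a concerted, asynchronous, suprafacial [4+2] cycloaddition; the closest known reaction is the cationic oxazaborolidine-catalysed Diels–Alder reaction of furans with 2,2,2-trifluoroethyl acrylate. The six-membered carbocycle is closed by the cycloaddition itself, both ring bonds (C1–C6 and C4–C5, target numbering) forming in the one step, and it appears as the 7-oxabicyclo[2.2.1]heptene with the furan oxygen as the C1–O–C4 bridge. The short, advanced bond should run from the unsubstituted acrylate carbon to the less hindered, methyl-bearing furan carbon (C4–C5), so the ester carbon closes onto the cyclopentyl-bearing carbon and the ester ends on C6. The ester stereocentre is set by the catalyst, which exposes one face of the bound acrylate, together with the endo mode favoured at −78 °C. The bridgehead centres C1 and C4 are set together by the furan face that is attacked; the cyclopentyl group gives little bias, and the face follows from the acrylate face, the endo mode and the regiochemistry taken together. The step therefore needs all three selectivities at once; they rest on the steric difference between the furan termini (methyl against a tertiary alkyl group), kinetic control at low temperature and the catalyst, and any exo or regioisomeric adduct, which would carry the opposite bridgehead configuration, is a separable isomer. The cyclopentane stereocentres and the secondary bromide are spectators. The adduct can revert to its components and is taken on at once.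

Step 8
Reactants: 14 2,2,2-trifluoroethyl (1S,2S,4S)-1-[(1R,3S)-3-bromo-1,2,2-trimethylcyclopentyl]-4-methyl-7-oxabicyclo[2.2.1]hept-5-ene-2-carboxylate
Product: 16 2,2,2-trifluoroethyl (1S,2S,4S,5R)-1-[(1R,3S)-3-bromo-1,2,2-trimethylcyclopentyl]-5-hydroxy-4-methyl-7-oxabicyclo[2.2.1]heptane-2-carboxylate (hydroxyl exo), via exo-organoborane 15 (not isolated)
Conditions: 9-BBN, THF, 0 °C → rt; then H2O2, pH 7 phosphate buffer, 0 °C → rt
Reagents that add atoms: hydrogen peroxide, OO
Why: Hydroboration–oxidation; the borane adds to the strained alkene from the exo face (syn to the oxygen bridge) with boron on C3 (target numbering), the alkene carbon away from the crowded cyclopentyl-bearing bridgehead, and buffered oxidation retains configuration and spares the ester. Saturating the alkene also ends the risk of cycloreversion.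

Step 9
Reactants: 16 2,2,2-trifluoroethyl (1S,2S,4S,5R)-1-[(1R,3S)-3-bromo-1,2,2-trimethylcyclopentyl]-5-hydroxy-4-methyl-7-oxabicyclo[2.2.1]heptane-2-carboxylate
Product: 18 2,2,2-trifluoroethyl (1S,2S,4S,5S)-5-bromo-1-[(1R,3S)-3-bromo-1,2,2-trimethylcyclopentyl]-4-methyl-7-oxabicyclo[2.2.1]heptane-2-carboxylate (ring bromine endo), via exo-triflate 17 (not isolated)
Conditions: Tf2O, pyridine, CH2Cl2, −30 °C; then Bu4NBr, toluene, 0 → 40 °C
Reagents that add atoms: tetrabutylammonium bromide, CCCC[N+](CCCC)(CCCC)CCCC.[Br-]
Why: Sulfonate displacement with inversion (SN2); bromide enters from the endo face, so the bromine ends anti to the oxygen bridge (5S), and the β-oxygen disfavours ionisation of the triflate and with it Wagner–Meerwein shift or retention.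

Step 10
Reactants: 18 2,2,2-trifluoroethyl (1S,2S,4S,5S)-5-bromo-1-[(1R,3S)-3-bromo-1,2,2-trimethylcyclopentyl]-4-methyl-7-oxabicyclo[2.2.1]heptane-2-carboxylate
Product: 19 2,2,2-trifluoroethyl (1S,2S,4S,5S)-4-bromo-2-[(1R,3S)-3-bromo-1,2,2-trimethylcyclopentyl]-5-chloro-2-hydroxy-5-methylcyclohexane-1-carboxylate
Conditions: TiCl4 (2.5 equiv), CH2Cl2, −78 → −40 °C; aq. NaHCO3
Reagents that add atoms: titanium tetrachloride, Cl[Ti](Cl)(Cl)Cl
Why: Proposed new method: TiCl4 binds the bridge oxygen and the ester; the C4–O bond, anti-periplanar to the endo C3–Br bond, should ionise with bromine participation to a bromonium ion, while heterolysis at C1 is disfavoured by the titanium-bound ester on the neighbouring C6; chloride returns from the chlorotitanate to C4 on the face the oxygen left while the ring is still a boat (two inversions, net retention), so chlorine ends cis to the C1 oxygen and trans to bromine; the closest known reaction types are Lewis-acid cleavage of 7-oxabicyclo[2.2.1]heptanes by halide and retentive substitution next to bromine through a bromonium ion (trans-bromohydrin to trans-dihalide).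

Step 11
Reactants: 19 2,2,2-trifluoroethyl (1S,2S,4S,5S)-4-bromo-2-[(1R,3S)-3-bromo-1,2,2-trimethylcyclopentyl]-5-chloro-2-hydroxy-5-methylcyclohexane-1-carboxylate
Product: 20 (1S,2S,4S,5S)-4-bromo-2-[(1R,3S)-3-bromo-1,2,2-trimethylcyclopentyl]-5-chloro-2-hydroxy-5-methylcyclohexane-1-carboxylic acid
Conditions: LiOH, THF/H2O, 0 °C; dilute HCl to pH 3, 0 °C
Reagents that add atoms: lithium hydroxide, [Li+].[OH-]
Why: Saponification of the activated trifluoroethyl ester at 0 °C, mild enough to leave the tertiary chloride and the bromides alone and to avoid retro-aldol cleavage of the β-hydroxy ester; no stereocentre is touched.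

Step 12
Reactants: 20 (1S,2S,4S,5S)-4-bromo-2-[(1R,3S)-3-bromo-1,2,2-trimethylcyclopentyl]-5-chloro-2-hydroxy-5-methylcyclohexane-1-carboxylic acid
Product: 22 (1R,3S,4S)-3-bromo-1-[(1R,3S)-3-bromo-1,2,2-trimethylcyclopentyl]-4-chloro-4-methylcyclohexan-1-ol, via thiohydroxamate ester 21 (not isolated)
Conditions: DCC, 1-hydroxypyridine-2(1H)-thione, 4-(dimethylamino)pyridine (cat.), CH2Cl2, 0 °C, dark; then t-BuSH, hν (visible), rt
Reagents that add atoms: none
Why: Barton reductive decarboxylation; the thiohydroxamate ester 21 fragments under visible light to the C6 radical, which has no β-halogen and is reduced by the thiol, while alkyl bromides and the tertiary chloride do not react with the thiyl chain carrier. The C6 stereocentre disappears and the remaining five are those of the target.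

## Compound list

1 | 2-methylfuran | Cc1ccco1 | starting material
2 | 3-methylcyclopent-2-en-1-one | CC1=CC(=O)CC1 | starting material
3 | (5-methylfuran-2-yl)lithium | [Li]c1ccc(C)o1 | intermediate
4 | dimethyl(5-methylfuran-2-yl)aluminium | C[Al](C)c1ccc(C)o1 | intermediate
5 | dimethyl{[(3R)-3-methyl-3-(5-methylfuran-2-yl)cyclopent-1-en-1-yl]oxy}aluminium | C[Al](C)OC1=C[C@](C)(c2ccc(C)o2)CC1 | intermediate
6 | (3R)-3-methyl-3-(5-methylfuran-2-yl)cyclopentan-1-one | O=C1CC[C@@](C)(c2ccc(C)o2)C1 | intermediate
7 | (2E,4R)-2-[(dimethylamino)methylidene]-4-methyl-4-(5-methylfuran-2-yl)cyclopentan-1-one | O=C1/C(=C/N(C)C)C[C@@](C)(c2ccc(C)o2)C1 | intermediate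
8 | (3R,5E)-5-[(dimethylamino)methylidene]-2,3-dimethyl-3-(5-methylfuran-2-yl)cyclopentan-1-one (both C2 epimers) | CC1C(=O)/C(=C/N(C)C)C[C@@]1(C)c1ccc(C)o1 | intermediate
9 | (3R,5E)-5-[(dimethylamino)methylidene]-2,2,3-trimethyl-3-(5-methylfuran-2-yl)cyclopentan-1-one | CC1(C)C(=O)/C(=C/N(C)C)C[C@@]1(C)c1ccc(C)o1 | intermediate
10 | (3R)-2,2,3-trimethyl-3-(5-methylfuran-2-yl)cyclopentan-1-one | CC1(C)C(=O)CC[C@@]1(C)c1ccc(C)o1 | intermediate
11 | (1R,3R)-2,2,3-trimethyl-3-(5-methylfuran-2-yl)cyclopentan-1-ol (hydroxyl trans to furyl) | CC1(C)[C@H](O)CC[C@@]1(C)c1ccc(C)o1 | intermediate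
12 | 2-[(1R,3S)-3-bromo-1,2,2-trimethylcyclopentyl]-5-methylfuran (bromine cis to furyl) | CC1(C)[C@@H](Br)CC[C@@]1(C)c1ccc(C)o1 | intermediate
13 | 2,2,2-trifluoroethyl acrylate | C=CC(=O)OCC(F)(F)F | starting material
14 | 2,2,2-trifluoroethyl (1S,2S,4S)-1-[(1R,3S)-3-bromo-1,2,2-trimethylcyclopentyl]-4-methyl-7-oxabicyclo[2.2.1]hept-5-ene-2-carboxylate (ester endo) | CC1(C)[C@@H](Br)CC[C@@]1(C)[C@]12O[C@](C)(C=C1)C[C@@H]2C(=O)OCC(F)(F)F | intermediate
15 | 2,2,2-trifluoroethyl (1S,2S,4S,5R)-5-(9-borabicyclo[3.3.1]nonan-9-yl)-1-[(1R,3S)-3-bromo-1,2,2-trimethylcyclopentyl]-4-methyl-7-oxabicyclo[2.2.1]heptane-2-carboxylate (boron exo) | CC1(C)[C@@H](Br)CC[C@@]1(C)[C@]12O[C@](C)([C@H](B3C4CCCC3CCC4)C1)C[C@@H]2C(=O)OCC(F)(F)F | intermediate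
16 | 2,2,2-trifluoroethyl (1S,2S,4S,5R)-1-[(1R,3S)-3-bromo-1,2,2-trimethylcyclopentyl]-5-hydroxy-4-methyl-7-oxabicyclo[2.2.1]heptane-2-carboxylate (hydroxyl exo) | CC1(C)[C@@H](Br)CC[C@@]1(C)[C@]12O[C@](C)([C@H](O)C1)C[C@@H]2C(=O)OCC(F)(F)F | intermediate
17 | 2,2,2-trifluoroethyl (1S,2S,4S,5R)-1-[(1R,3S)-3-bromo-1,2,2-trimethylcyclopentyl]-4-methyl-5-(trifluoromethanesulfonyloxy)-7-oxabicyclo[2.2.1]heptane-2-carboxylate (triflate exo) | CC1(C)[C@@H](Br)CC[C@@]1(C)[C@]12O[C@](C)([C@H](OS(=O)(=O)C(F)(F)F)C1)C[C@@H]2C(=O)OCC(F)(F)F | intermediate
18 | 2,2,2-trifluoroethyl (1S,2S,4S,5S)-5-bromo-1-[(1R,3S)-3-bromo-1,2,2-trimethylcyclopentyl]-4-methyl-7-oxabicyclo[2.2.1]heptane-2-carboxylate (ring bromine endo) | CC1(C)[C@@H](Br)CC[C@@]1(C)[C@]12O[C@](C)([C@@H](Br)C1)C[C@@H]2C(=O)OCC(F)(F)F | intermediate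
19 | 2,2,2-trifluoroethyl (1S,2S,4S,5S)-4-bromo-2-[(1R,3S)-3-bromo-1,2,2-trimethylcyclopentyl]-5-chloro-2-hydroxy-5-methylcyclohexane-1-carboxylate | CC1(C)[C@@H](Br)CC[C@@]1(C)[C@@]1(O)[C@@H](C(=O)OCC(F)(F)F)C[C@](C)(Cl)[C@@H](Br)C1 | intermediate
20 | (1S,2S,4S,5S)-4-bromo-2-[(1R,3S)-3-bromo-1,2,2-trimethylcyclopentyl]-5-chloro-2-hydroxy-5-methylcyclohexane-1-carboxylic acid | CC1(C)[C@@H](Br)CC[C@@]1(C)[C@@]1(O)[C@@H](C(=O)O)C[C@](C)(Cl)[C@@H](Br)C1 | intermediate
21 | 2-thioxopyridin-1(2H)-yl (1S,2S,4S,5S)-4-bromo-2-[(1R,3S)-3-bromo-1,2,2-trimethylcyclopentyl]-5-chloro-2-hydroxy-5-methylcyclohexane-1-carboxylate | CC1(C)[C@@H](Br)CC[C@@]1(C)[C@@]1(O)[C@@H](C(=O)ON2C=CC=CC2=S)C[C@](C)(Cl)[C@@H](Br)C1 | intermediate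
22 | (1R,3S,4S)-3-bromo-1-[(1R,3S)-3-bromo-1,2,2-trimethylcyclopentyl]-4-chloro-4-methylcyclohexan-1-ol | CC1(C)[C@@H](Br)CC[C@@]1(C)[C@@]1(O)CC[C@](C)(Cl)[C@@H](Br)C1 | target

## Step count and least certain steps

Total: 12 steps. Longest linear sequence: 12 steps (1 and 2 to 22; 13 enters at step 7).

**Step 10 (bridge opening).** This is the step most likely to fail.
- The C1–O bond may break instead of the C4–O bond, since C1 is tertiary and relieved of strain on ionisation; the cation would then undergo 1,2-shift with expansion of the cyclopentane, or lose a proton.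
- Chloride may open the bromonium ion at C3 instead of C4.
- The C4 cation may lose a proton.
- The product alkoxide may be re-ionised by excess TiCl4.

The fallback uses known reactions, gives up the bridge as the control element, and runs from 18 back to 22. Saponification of 18 (LiOH, THF/H2O, 0 °C) gives the bromo ether acid F1, and Barton decarboxylation as in step 12 gives the ester-free bromo ether F2. Zinc (NH4Cl, EtOH, reflux) then effects reductive β-elimination (Boord type); it can break only the C4–O bond, because only that oxygen is β to the C3 bromine, and gives the cyclohexenol F3 (the same compound as A3). Trifluoroacetic anhydride and pyridine mask the tertiary hydroxyl as the trifluoroacetate F4 so that it cannot close back onto C4. Bu4N[BrCl2] adds BrCl anti with chloride at the tertiary carbon. The adduct with bromine on the face away from the axial acyloxy group is the bromochloro trifluoroacetate F5; the adduct with bromine and acyloxy group 1,3-diaxial is the expected by-product and would be removed by chromatography. K2CO3 in MeOH at 0 °C cleaves the trifluoroacetate and returns to 22.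

**Step 7 (key step).**
- Bond formation at the cyclopentyl-bearing furan carbon may be slow, and the adduct may revert on warming.
- Facial control may erode, because any exo or regioisomeric mode of addition delivers the opposite bridgehead configuration.
- If the regiochemistry as a whole turned out reversed, the same catalyst would attack the other furan face, and the ester would no longer sit beside C1.

Fallback, from 12 and 13 back to 14: run the cycloaddition with the achiral Lewis acid HfCl4 in CH2Cl2 at low temperature, without facial control. Because the cyclopentane stereocentres are fixed, 14 and the bridgehead diastereomer F6 are diastereomers, and 14 is separated by chromatography.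

**Step 9 (endo bromide).** Backside attack from the endo face at a secondary carbon beside a fully substituted bridgehead may be slow; the triflate may then be lost by elimination or hydrolysis.

Fallback, from 14 back to 18, changing from nucleophilic to electrophilic bromination: hydroborate 14 with dicyclohexylborane in place of 9-BBN to give the dicyclohexyl organoborane F7. Without isolation, treat it with Br2 and NaOCH2CF3 in THF at 0 °C in the dark. This base-induced bromination of organoboranes replaces boron by bromine with inversion (exo boron to endo bromide), and the alkoxide is matched to the ester. The sequence leaves out 16 and 17.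

**Step 1 (quaternary centre).** Transfer of the furyl group from aluminium may be slower or less face-selective than that of simple aryl groups, and methyl transfer may compete.

Fallback, from 1 back to 6, adding the methyl group instead of the furyl group: add (5-methylfuran-2-yl)lithium 3 to commercial 3-ethoxycyclopent-2-en-1-one to give the carbinol F8, which is hydrolysed by dilute acid in the work-up to the furyl enone F9. Copper-catalysed enantioselective conjugate addition of Me3Al (Cu(OTf)2 with the carbene silver complex of step 1, in whichever enantiomeric form gives the R centre) then leads to 6.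

## Further compounds

F1 | step 10 | (1S,2S,4S,5S)-5-bromo-1-[(1R,3S)-3-bromo-1,2,2-trimethylcyclopentyl]-4-methyl-7-oxabicyclo[2.2.1]heptane-2-carboxylic acid | CC1(C)[C@@H](Br)CC[C@@]1(C)[C@]12O[C@](C)([C@@H](Br)C1)C[C@@H]2C(=O)O
F2 | step 10 | (1S,2S,4R)-2-bromo-4-[(1R,3S)-3-bromo-1,2,2-trimethylcyclopentyl]-1-methyl-7-oxabicyclo[2.2.1]heptane | CC1(C)[C@@H](Br)CC[C@@]1(C)[C@]12O[C@](C)([C@@H](Br)C1)CC2
F3 | step 10 | (1R)-1-[(1R,3S)-3-bromo-1,2,2-trimethylcyclopentyl]-4-methylcyclohex-3-en-1-ol | CC1(C)[C@@H](Br)CC[C@@]1(C)[C@@]1(O)CCC(C)=CC1
F4 | step 10 | (1R)-1-[(1R,3S)-3-bromo-1,2,2-trimethylcyclopentyl]-4-methylcyclohex-3-en-1-yl trifluoroacetate | CC1(C)[C@@H](Br)CC[C@@]1(C)[C@@]1(OC(=O)C(F)(F)F)CCC(C)=CC1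
F5 | step 10 | (1R,3S,4S)-3-bromo-1-[(1R,3S)-3-bromo-1,2,2-trimethylcyclopentyl]-4-chloro-4-methylcyclohexyl trifluoroacetate | CC1(C)[C@@H](Br)CC[C@@]1(C)[C@@]1(OC(=O)C(F)(F)F)CC[C@](C)(Cl)[C@@H](Br)C1
F6 | step 7 | 2,2,2-trifluoroethyl (1R,2R,4R)-1-[(1R,3S)-3-bromo-1,2,2-trimethylcyclopentyl]-4-methyl-7-oxabicyclo[2.2.1]hept-5-ene-2-carboxylate (ester endo) | CC1(C)[C@@H](Br)CC[C@@]1(C)[C@@]12O[C@@](C)(C=C1)C[C@H]2C(=O)OCC(F)(F)F
F7 | step 9 | 2,2,2-trifluoroethyl (1S,2S,4S,5R)-1-[(1R,3S)-3-bromo-1,2,2-trimethylcyclopentyl]-5-(dicyclohexylboranyl)-4-methyl-7-oxabicyclo[2.2.1]heptane-2-carboxylate | CC1(C)[C@@H](Br)CC[C@@]1(C)[C@]12O[C@](C)([C@H](B(C3CCCCC3)C3CCCCC3)C1)C[C@@H]2C(=O)OCC(F)(F)F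
F8 | step 1 | 3-ethoxy-1-(5-methylfuran-2-yl)cyclopent-2-en-1-ol (racemic) | CCOC1=CC(O)(c2ccc(C)o2)CC1
F9 | step 1 | 3-(5-methylfuran-2-yl)cyclopent-2-en-1-one | O=C1C=C(c2ccc(C)o2)CC1
A1 | alternative 1 | 1-[8-(triethylsilyloxy)-1,4-dioxaspiro[4.5]decan-8-yl]-2,2-dimethylbicyclo[3.1.0]hexan-3-ol (cyclopropane syn to the hydroxyl) | CC1(C)[C@H](O)C[C@@H]2C[C@]12C1(O[Si](CC)(CC)CC)CCC3(CC1)OCCO3
A2 | alternative 2 | (2S)-2-(8-hydroxy-1,4-dioxaspiro[4.5]decan-8-yl)-2-methylcyclopentan-1-one | O=C1CCC[C@@]1(C)C1(O)CCC2(CC1)OCCO2
A3 | alternative 3 | (1R)-1-[(1R,3S)-3-bromo-1,2,2-trimethylcyclopentyl]-4-methylcyclohex-3-en-1-ol | CC1(C)[C@@H](Br)CC[C@@]1(C)[C@@]1(O)CCC(C)=CC1
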